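## Retrosynthetic overview
1. The C7–CH2–C7' bridge is cut last. This gives lactone 9 (as its ortho-quinone methide, released from a Mannich base), decarboxycitrinin 11 and a one-carbon iminium salt. Both halves come from one chiral intermediate.
2. The pyran quinone methide ring of 11 is the lactone ring of 9 after lactone-to-lactol reduction and loss of water.
3. Key disconnection: the alkyl C3–O2 bond of the lactone ring. It leads back to the achiral alkenylbenzoic acid 7. An enantioselective 6-endo anti-Markovnikov hydrolactonization closes the heterocycle and sets C3 and C4.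
4. Acid 7 comes from acid 5 and 2-bromobut-2-ene by ortho C–H alkenylation. Acid 5 comes from 2,4-dimethoxytoluene and CO2.
5. Ring order: the benzene ring is bought, the lactone ring is made in step 4, half of it is converted to the pyran quinone methide in step 6, and the halves are joined in step 7.

Assumption: the sense of induction of the chiral anion in step 4 cannot be predicted, so the antipode giving (3R,4S)-8 is fixed in the first run. Compound 6 is drawn as the E isomer, although the cheaper E/Z mixture also serves because step 4 erases the alkene geometry.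

## Route

Step 1
Reactants: 1 2,4-dimethoxytoluene
Product: 2 1-bromo-2,4-dimethoxy-5-methylbenzene
Conditions: NBS (1.05 equiv), MeCN, 0 °C to rt, dark
Reagents that add atoms: N-bromosuccinimide, O=C1CCC(=O)N1Br
Why: Electrophilic aromatic bromination goes to C5 (para to one methoxy, ortho to the other), because the site between the two methoxy groups is sterically shielded.

Step 2
Reactants: 2 1-bromo-2,4-dimethoxy-5-methylbenzene; 3 carbon dioxide
Product: 5 2,4-dimethoxy-5-methylbenzoic acid, via aryllithium 4 (not isolated)
Conditions: n-BuLi (1.1 equiv), THF, −78 °C; then dry CO2, −78 °C to rt; then 1 M HCl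
Reagents that add atoms: carbon dioxide (3), O=C=O
Why: Bromine–lithium exchange followed by carboxylation of the aryllithium places the future C1 carbonyl carbon regiospecifically.

Step 3
Reactants: 5 2,4-dimethoxy-5-methylbenzoic acid; 6 (E)-2-bromobut-2-ene
Product: 7 2-[(E)-but-2-en-2-yl]-4,6-dimethoxy-3-methylbenzoic acid
Conditions: [RuCl2(p-cymene)]2 (5 mol %), PCy3 (10 mol %), K2CO3 (2 equiv), 6 (2 equiv), NMP, 120 °C, sealed tube; then cold 1 M HCl
Reagents that add atoms: (E)-2-bromobut-2-ene (6), C/C=C(/Br)C
Why: Carboxylate-directed ruthenium-catalysed ortho C–H alkenylation with an alkenyl bromide (metalation–deprotonation, oxidative addition, reductive elimination with retained geometry) can only strike the single free ortho C–H, so the regiochemistry is unambiguous.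

Step 4
Reactants: 7 2-[(E)-but-2-en-2-yl]-4,6-dimethoxy-3-methylbenzoic acid
Product: 8 (3R,4S)-6,8-dimethoxy-3,4,5-trimethylisochroman-1-one
Conditions: 3,6-di-tert-butyl-9-mesityl-10-phenylacridinium salt of a confined BINOL-derived imidodiphosphate anion (5 mol %), PhSSPh (10 mol %), CH2Cl2, 450 nm LEDs, −20 °C, N2; recrystallise
Reagents that add atoms: none
Why: Proposed new method: asymmetric counteranion-directed photoredox anti-Markovnikov hydrolactonization. The excited acridinium oxidises the electron-rich alkenylarene to its radical cation, which stays ion-paired with the chiral imidodiphosphate, and that anion also hydrogen-bonds the CO2H. The di-ortho-flanked alkene stands perpendicular to the ring, so its two faces belong to two rapidly interconverting enantiomeric conformers, and the anion selects one for 6-endo attack of the carboxyl oxygen on the less substituted alkene carbon (new C3–O2 bond, C3 = R). The tertiary benzylic C4 radical then takes H from PhSH on the face that lets the C4 methyl turn pseudoaxial, away from the peri C5 methyl and anti to the pseudoaxial C3 methyl (C4 = S, trans). Electron transfer from the acridinyl radical to the thiyl radical, followed by protonation of thiolate by the chiral acid, closes both cycles. The closest known reaction types are racemic acridinium/thiol anti-Markovnikov hydroacyloxylation and hydroetherification of alkenes, and chiral-anion-paired photoredox reactions of styrene radical cations.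

Step 5
Reactants: 8 (3R,4S)-6,8-dimethoxy-3,4,5-trimethylisochroman-1-one
Product: 9 (3R,4S)-6,8-dihydroxy-3,4,5-trimethylisochroman-1-one
Conditions: BBr3 (5 equiv), CH2Cl2, −78 °C to rt; then H2O
Reagents that add atoms: none
Why: Lewis-acid aryl methyl ether cleavage removes both methyl groups (the one peri to the carbonyl first) without touching the secondary alkyl lactone or either stereocentre.

Step 6
Reactants: 9 (3R,4S)-6,8-dihydroxy-3,4,5-trimethylisochroman-1-one
Product: 11 decarboxycitrinin (3R,4S)-6-hydroxy-3,4,5-trimethyl-3,4-dihydro-8H-isochromen-8-one, via lactol 10 (not isolated)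
Conditions: i-Bu2AlH (4 equiv), CH2Cl2, −78 °C; then 1 M HCl, 0 °C to rt
Reagents that add atoms: none
Why: In this partial lactone reduction two equivalents of hydride form aluminium phenoxides and a third gives a chelated tetrahedral aluminate that survives at −78 °C, and acid then dehydrates lactol 10 through the hydroxy-stabilised benzylic cation to the quinone methide, leaving C3 and C4 untouched.

Step 7
Reactants: 9 (3R,4S)-6,8-dihydroxy-3,4,5-trimethylisochroman-1-one; 12 N,N-dimethylmethyleneiminium iodide; 11 decarboxycitrinin
Product: 15 dicitrinone G, via Mannich base 13 (not isolated), via ortho-quinone methide 14 (not isolated)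
Conditions: 12 (1.0 equiv), NaOAc (1.1 equiv), AcOH, 40 °C; then 11 (1.0 equiv), 70 °C; dilute HCl wash, chromatography
Reagents that add atoms: N,N-dimethylmethyleneiminium iodide (12), C=[N+](C)C.[I-]
Why: Mannich aminomethylation at C7, the only free ring carbon of 9, is followed by retro-Mannich release of ortho-quinone methide 14 and Michael addition of the vinylogous acid 11 through its C7; pre-activating the less nucleophilic partner suppresses homodimers, the amine stays protonated in AcOH, and adducts containing a minor enantiomer are separable diastereomers, which raises the ee.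

## Compound list
1 | 2,4-dimethoxytoluene | Cc1ccc(OC)cc1OC | starting material
2 | 1-bromo-2,4-dimethoxy-5-methylbenzene | Cc1cc(Br)c(OC)cc1OC | intermediate
3 | carbon dioxide | O=C=O | starting material
4 | (2,4-dimethoxy-5-methylphenyl)lithium | Cc1cc([Li])c(OC)cc1OC | intermediate
5 | 2,4-dimethoxy-5-methylbenzoic acid | Cc1cc(C(=O)O)c(OC)cc1OC | intermediate
6 | (E)-2-bromobut-2-ene | C/C=C(/Br)C | starting material
7 | 2-[(E)-but-2-en-2-yl]-4,6-dimethoxy-3-methylbenzoic acid | C/C=C(\C)c1c(C)c(OC)cc(OC)c1C(=O)O | intermediate
8 | (3R,4S)-6,8-dimethoxy-3,4,5-trimethylisochroman-1-one | c1c(OC)c(C)c2c(c1OC)C(=O)O[C@H](C)[C@H]2C | intermediate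
9 | (3R,4S)-6,8-dihydroxy-3,4,5-trimethylisochroman-1-one | c1c(O)c(C)c2c(c1O)C(=O)O[C@H](C)[C@H]2C | intermediate
10 | (3R,4S)-3,4,5-trimethylisochroman-1,6,8-triol (lactol, C1 epimers) | c1c(O)c(C)c2c(c1O)C(O)O[C@H](C)[C@H]2C | intermediate
11 | decarboxycitrinin, (3R,4S)-6-hydroxy-3,4,5-trimethyl-3,4-dihydro-8H-isochromen-8-one | CC1=C2C(=CO[C@H](C)[C@H]2C)C(=O)C=C1O | intermediate
12 | N,N-dimethylmethyleneiminium iodide | C=[N+](C)C.[I-] | starting material
13 | (3R,4S)-7-[(dimethylamino)methyl]-6,8-dihydroxy-3,4,5-trimethylisochroman-1-one | CN(C)Cc1c(O)c(C)c2c(c1O)C(=O)O[C@H](C)[C@H]2C | intermediate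
14 | (3R,4S)-8-hydroxy-3,4,5-trimethyl-7-methylidene-3,4-dihydro-1H-isochromene-1,6(7H)-dione (ortho-quinone methide) | C=C1C(=O)C(C)=C2C(=C1O)C(=O)O[C@H](C)[C@H]2C | intermediate
15 | dicitrinone G | CC1=C2C(=CO[C@H](C)[C@H]2C)C(=O)C(Cc2c(O)c(C)c3c(c2O)C(=O)O[C@H](C)[C@H]3C)=C1O | target

## Step count and weak points
Total step count: 7. Longest linear sequence: 7 (1 → 2 → 5 → 7 → 8 → 9 → 11 → 15; compound 9 feeds both step 6 and step 7).

**Step 4 (the proposed new step).**
- The alkene is twisted out of conjugation, so the hole may stay on the arene and cyclisation may be slow.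
- The ee and the trans/cis ratio at C4 are unproven.
- Acid-promoted Markovnikov closure to the phthalide could compete.

The fallback uses known chemistry, sets out from geometrically pure 7 and comes back at 8. MeI and K2CO3 in DMF give methyl 2-[(E)-but-2-en-2-yl]-4,6-dimethoxy-3-methylbenzoate F1. F1 undergoes asymmetric hydroboration with monoisopinocampheylborane prepared from (−)-α-pinene (THF, −25 °C). This is a syn addition that places boron on the less hindered alkene carbon. Oxidation with NaBO3·4H2O proceeds with retention and gives methyl 2-[(2S,3R)-3-hydroxybutan-2-yl]-4,6-dimethoxy-3-methylbenzoate F2. Catalytic TsOH in toluene lactonises F2 to 8, and recrystallisation raises the ee.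

**Step 3.**
- The only ortho C–H lies next to a methyl group, and the alkenyl bromide is alpha-branched, so turnover may be poor.
- Protodecarboxylation may intervene.

The fallback sets out from 5 and comes back at 7. Oxidative annulation of 5 with but-2-yne ([Cp*RhCl2]2, Cu(OAc)2, DMF, 120 °C) uses insertion of the smallest internal alkyne instead of a hindered coupling. It gives 6,8-dimethoxy-3,4,5-trimethyl-1H-isochromen-1-one F3. Hydrogenation (H2, Pd/C, EtOAc) gives racemic cis-6,8-dimethoxy-3,4,5-trimethylisochroman-1-one F4. LiN(i-Pr)2 in THF (−78 to 0 °C) removes the C4 proton, and the benzylic anion expels the carboxylate (E1cB). This returns 7 as an E/Z mixture, which step 4 tolerates.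

**Step 6.**
- The aluminium phenoxides deactivate the lactone.
- Premature collapse of the aluminate to the quinone methide would allow over-reduction to the isochroman.

The fallback sets out from 8 and comes back at 11 by reducing before deprotecting. Treatment of 8 with i-Bu2AlH (1.2 equiv, CH2Cl2, −78 °C) gives (3R,4S)-6,8-dimethoxy-3,4,5-trimethylisochroman-1-ol F5. BBr3 (CH2Cl2, −78 to 0 °C) then ionises the lactol, cleaves both methyl ethers and delivers 11 on aqueous work-up.

## Further compounds
F1 | step 4 | methyl 2-[(E)-but-2-en-2-yl]-4,6-dimethoxy-3-methylbenzoate | C/C=C(\C)c1c(C)c(OC)cc(OC)c1C(=O)OC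
F2 | step 4 | methyl 2-[(2S,3R)-3-hydroxybutan-2-yl]-4,6-dimethoxy-3-methylbenzoate | O[C@H](C)[C@H](c1c(C)c(OC)cc(OC)c1C(=O)OC)C
F3 | step 3 | 6,8-dimethoxy-3,4,5-trimethyl-1H-isochromen-1-one | c1c(OC)c(C)c2c(c1OC)C(=O)OC(C)=C2C
F4 | step 3 | racemic cis-6,8-dimethoxy-3,4,5-trimethylisochroman-1-one (one enantiomer drawn) | c1c(OC)c(C)c2c(c1OC)C(=O)O[C@H](C)[C@@H]2C
F5 | step 6 | (3R,4S)-6,8-dimethoxy-3,4,5-trimethylisochroman-1-ol (C1 epimers) | c1c(OC)c(C)c2c(c1OC)C(O)O[C@H](C)[C@H]2C
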